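The target is a depside whose benzoyl ring A bears oxygen at C2 and C4, propyl at C6 and the ester carboxyl at C1, the pattern left by a linear 3,5,7-trioxodecanoate folded head to tail. The route therefore disconnects ring A at C1–C6. An open-chain triketo ester, already attached through its C1 carboxyl to the ring B 4-oxygen of benzyl olivetolate, is closed by intramolecular aldol condensation (chain C2 onto the C7 ketone) and dehydration. This creates the whole resorcylate ring with the hindered depside ester in place. The chain comes from a diketo-dioxinone via an acylketene; O-methylation, C3 chlorination and debenzylation finish the synthesis.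

Key step: step 6

Remark: the target is achiral; the ring B 2-hydroxyl is carried free throughout because its hydrogen bond to the ester carbonyl keeps it inert, and the triketo ester and the cyclic aldol are drawn as single tautomers of what will be tautomeric mixtures.

Step 1
Reactants: 1 2,2,6-trimethyl-4H-1,3-dioxin-4-one; 2 acetyl chloride
Product: 3 2,2-dimethyl-6-(2-oxopropyl)-4H-1,3-dioxin-4-one
Conditions: 1 (2 equiv), LiN(SiMe3)2 (2 equiv), THF, −78 °C; then 2 (1 equiv), −78 °C; 1 M HCl quench
Reagents that add atoms: none
Why: Vinylogous Claisen acylation, in which the extended lithium dienolate formed at the 6-methyl group is C-acylated at its terminus by the acid chloride while the second equivalent of dienolate takes up the more acidic proton of the product.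

Step 2
Reactants: 4 butanoyl chloride
Product: 5 N-methoxy-N-methylbutanamide
Conditions: MeNHOMe·HCl, K2CO3, CH2Cl2–H2O, 0 °C → rt
Reagents that add atoms: N,O-dimethylhydroxylamine hydrochloride, CNOC.Cl
Why: Schotten–Baumann acylation of the liberated hydroxylamine by a simple acid chloride, a routine Weinreb amide formation.

Step 3
Reactants: 3 2,2-dimethyl-6-(2-oxopropyl)-4H-1,3-dioxin-4-one; 5 N-methoxy-N-methylbutanamide
Product: 6 6-(2,4-dioxoheptyl)-2,2-dimethyl-4H-1,3-dioxin-4-one
Conditions: LiN(i-Pr)2 (2.2 equiv), THF, −78 °C; then 5, −78 → −30 °C; 1 M HCl quench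
Reagents that add atoms: none
Why: Claisen-type acylation of a ketone dianion, whose more reactive terminal carbon (the former methyl group) adds to the Weinreb amide to give a chelated tetrahedral adduct that persists until the quench, so that neither over-addition nor proton transfer to unreacted dianion should interfere.

Step 4
Reactants: 7 olivetolic acid
Product: 8 benzyl 2,4-dihydroxy-6-pentylbenzoate
Conditions: BnBr, KHCO3, DMF, rt
Reagents that add atoms: benzyl bromide, BrCc1ccccc1
Why: SN2 O-alkylation of the carboxylate, because hydrogen carbonate ionizes only the carboxylic acid and leaves both phenols free, and room temperature avoids decarboxylation of the β-resorcylic acid.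

Step 5
Reactants: 6 6-(2,4-dioxoheptyl)-2,2-dimethyl-4H-1,3-dioxin-4-one; 8 benzyl 2,4-dihydroxy-6-pentylbenzoate
Product: 10 benzyl 2-hydroxy-6-pentyl-4-[(3,5,7-trioxodecanoyl)oxy]benzoate, via acylketene 9 (not isolated)
Conditions: 8 (1.3 equiv), PhMe, 110 °C, short heating; concentrate and carry the crude ester forward
Reagents that add atoms: none
Why: Retro-hetero-Diels–Alder loss of acetone from the dioxinone releases acylketene 9, which is captured by O–H addition of the free 4-hydroxyl of 8 (the 2-hydroxyl is tied up in its hydrogen bond to the ester carbonyl), as in the acetoacetylation of phenols with dioxinones, and the excess of phenol should outpace lactonization of the ketene to a pyranone.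

Step 6
Reactants: 10 benzyl 2-hydroxy-6-pentyl-4-[(3,5,7-trioxodecanoyl)oxy]benzoate
Product: 12 benzyl 4-[(2,4-dihydroxy-6-propylbenzoyl)oxy]-2-hydroxy-6-pentylbenzoate, via cyclic aldol 11 (not isolated)
Conditions: Et3N (2 equiv), CH2Cl2, 0 °C → rt; then HCl (4 M in dioxane), rt
Reagents that add atoms: none
Why: Et3N reversibly enolizes the β-keto ester terminus and chain C2 adds to the C7 ketone to give cyclic aldol 11, which loses water on acidification and tautomerizes to the aromatic 2,4-dihydroxy-6-propylbenzoate. The closest known reaction type is the biomimetic aldol aromatization of 3,5,7-triketo esters made by acylketene capture. Ring A closes in a 6-(enolendo)-exo-trig mode, forming its C1–C6 bond, and no stereocentre is set because the carbinol carbon of 11 becomes aromatic. The step needs mode selectivity: C2-to-C7 aldol addition must beat C6-to-C1 Claisen closure, lactonization through the C5 enol oxygen and E1cB loss of a ketene, each of which would expel the ring B phenoxide. The substrate secures this because C7 is a ketone, far more electrophilic towards a carbon nucleophile than the ester carbon C1, and because a weak amine base in an aprotic solvent free of nucleophiles forms only mono-enolates and offers nothing that can attack the aryl ester. Aromatization then makes the aldol pathway irreversible.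

Step 7
Reactants: 12 benzyl 4-[(2,4-dihydroxy-6-propylbenzoyl)oxy]-2-hydroxy-6-pentylbenzoate
Product: 13 benzyl 2-hydroxy-4-[(2-hydroxy-4-methoxy-6-propylbenzoyl)oxy]-6-pentylbenzoate
Conditions: MeI (1.1 equiv), K2CO3 (1.1 equiv), acetone, rt
Reagents that add atoms: iodomethane, CI
Why: Williamson ether synthesis in which one equivalent of carbonate ionizes only the ring A 4-hydroxyl, which is para to the ester carbonyl and not hydrogen-bonded, while both ortho-hydroxyls stay chelated to their ester carbonyls and unreactive.

Step 8
Reactants: 13 benzyl 2-hydroxy-4-[(2-hydroxy-4-methoxy-6-propylbenzoyl)oxy]-6-pentylbenzoate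
Product: 14 benzyl 4-[(3-chloro-2-hydroxy-4-methoxy-6-propylbenzoyl)oxy]-2-hydroxy-6-pentylbenzoate
Conditions: SO2Cl2 (1.0 equiv), 2,2,6,6-tetramethylpiperidine (10 mol%), PhMe, 0 °C → rt
Reagents that add atoms: sulfuryl chloride, O=S(=O)(Cl)Cl
Why: Amine-catalysed ortho-selective electrophilic chlorination of a phenol, in which the N-chloroamine formed from the catalyst hydrogen-bonds to the ring A 2-hydroxyl and delivers chlorine to C3, the only carbon ortho to it, on the ring that carries two donor oxygens and is therefore much more reactive than the acyloxy-substituted ring B.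

Step 9
Reactants: 14 benzyl 4-[(3-chloro-2-hydroxy-4-methoxy-6-propylbenzoyl)oxy]-2-hydroxy-6-pentylbenzoate
Product: 15 4-[(3-chloro-2-hydroxy-4-methoxy-6-propylbenzoyl)oxy]-2-hydroxy-6-pentylbenzoic acid
Conditions: H2 (1 atm), Pd/C, EtOAc, rt, stopped at full conversion
Reagents that add atoms: none
Why: Hydrogenolysis of the benzylic C–O bond over Pd/C is fast under neutral conditions, under which the electron-rich, doubly ortho-substituted aryl chloride and the aryl ester should not be reduced.

Compound list
1 | 2,2,6-trimethyl-4H-1,3-dioxin-4-one | CC1=CC(=O)OC(C)(C)O1 | starting material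
2 | acetyl chloride | CC(=O)Cl | starting material
3 | 2,2-dimethyl-6-(2-oxopropyl)-4H-1,3-dioxin-4-one | CC(=O)CC1=CC(=O)OC(C)(C)O1 | intermediate
4 | butanoyl chloride | CCCC(=O)Cl | starting material
5 | N-methoxy-N-methylbutanamide | CCCC(=O)N(C)OC | intermediate
6 | 6-(2,4-dioxoheptyl)-2,2-dimethyl-4H-1,3-dioxin-4-one | CCCC(=O)CC(=O)CC1=CC(=O)OC(C)(C)O1 | intermediate
7 | olivetolic acid (2,4-dihydroxy-6-pentylbenzoic acid) | CCCCCc1cc(O)cc(O)c1C(=O)O | starting material
8 | benzyl 2,4-dihydroxy-6-pentylbenzoate | CCCCCc1cc(O)cc(O)c1C(=O)OCc1ccccc1 | intermediate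
9 | 3,5,7-trioxodec-1-en-1-one (acylketene, formed and consumed in step 5) | CCCC(=O)CC(=O)CC(=O)C=C=O | intermediate
10 | benzyl 2-hydroxy-6-pentyl-4-[(3,5,7-trioxodecanoyl)oxy]benzoate | CCCC(=O)CC(=O)CC(=O)CC(=O)Oc1cc(CCCCC)c(C(=O)OCc2ccccc2)c(O)c1 | intermediate
11 | benzyl 4-[(2,6-dihydroxy-4-oxo-6-propylcyclohex-1-ene-1-carbonyl)oxy]-2-hydroxy-6-pentylbenzoate (cyclic aldol, racemic at the carbinol carbon, formed and consumed in step 6) | CCCC1(O)CC(=O)CC(O)=C1C(=O)Oc1cc(CCCCC)c(C(=O)OCc2ccccc2)c(O)c1 | intermediate
12 | benzyl 4-[(2,4-dihydroxy-6-propylbenzoyl)oxy]-2-hydroxy-6-pentylbenzoate | CCCc1cc(O)cc(O)c1C(=O)Oc1cc(CCCCC)c(C(=O)OCc2ccccc2)c(O)c1 | intermediate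
13 | benzyl 2-hydroxy-4-[(2-hydroxy-4-methoxy-6-propylbenzoyl)oxy]-6-pentylbenzoate | CCCc1cc(OC)cc(O)c1C(=O)Oc1cc(CCCCC)c(C(=O)OCc2ccccc2)c(O)c1 | intermediate
14 | benzyl 4-[(3-chloro-2-hydroxy-4-methoxy-6-propylbenzoyl)oxy]-2-hydroxy-6-pentylbenzoate | CCCc1cc(OC)c(Cl)c(O)c1C(=O)Oc1cc(CCCCC)c(C(=O)OCc2ccccc2)c(O)c1 | intermediate
15 | 4-[(3-chloro-2-hydroxy-4-methoxy-6-propylbenzoyl)oxy]-2-hydroxy-6-pentylbenzoic acid | CCCCCc1cc(OC(=O)c2c(CCC)cc(OC)c(Cl)c2O)cc(O)c1C(=O)O | target

Total step count: 9. Longest linear sequence: 7 steps (steps 1, 3, 5, 6, 7, 8 and 9, counted from 1).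

Steps most likely to fail

Step 6. The enolized chain may close in the Claisen or lactone mode, or fragment by E1cB, each time with loss of the ring B phenoxide instead of aldol closure. The fallback sets out from 6, uses 8 again and comes back at 13; it also bypasses the ketene capture of step 5. Diketo-dioxinone 6 would itself be cyclized with Et3N in CH2Cl2, the dioxinone C5 adding to the terminal ketone in the same aldol mode while the acetonide, which cannot leave, holds the carboxyl. This should give 7-hydroxy-2,2-dimethyl-5-propyl-4H-1,3-benzodioxin-4-one F1. Methylation (MeI, K2CO3, acetone) would give 7-methoxy-2,2-dimethyl-5-propyl-4H-1,3-benzodioxin-4-one F2. Saponification (KOH, aqueous DMSO, then HCl) would release 2-hydroxy-4-methoxy-6-propylbenzoic acid F3. Mixed-anhydride esterification of this acid with phenol 8 (trifluoroacetic anhydride, PhMe, rt), a classical depside coupling that takes place at the free 4-hydroxyl of 8, would then return to the route at 13.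

Step 8. Site selectivity of the chlorination may be poor: attack at ring A C5 para to the hydroxyl, double chlorination, or attack on ring B. The fallback sets out from 13 and comes back at 15. NBS in MeCN at 0 °C should first occupy ring A C5, the position para to the 2-hydroxyl that an undirected electrophile prefers, giving benzyl 4-[(5-bromo-2-hydroxy-4-methoxy-6-propylbenzoyl)oxy]-2-hydroxy-6-pentylbenzoate F4 (ring A numbered from its carbonyl-bearing carbon). SO2Cl2 in CH2Cl2 would then chlorinate the only free ring A position, C3, to give benzyl 4-[(5-bromo-3-chloro-2-hydroxy-4-methoxy-6-propylbenzoyl)oxy]-2-hydroxy-6-pentylbenzoate F5. Hydrogenolysis over Pd/C with NaOAc in EtOAc–EtOH, stopped once the bromide is consumed, would remove the benzyl group and the more labile aryl bromine together and leave the chlorine, arriving at 15.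

Step 9. The aryl chlorine may be lost reductively during debenzylation. The fallback sets out from 13 and comes back at 15. The benzyl ester would be hydrogenolysed before any halogen is present (H2, Pd/C, EtOAc) to give 2-hydroxy-4-[(2-hydroxy-4-methoxy-6-propylbenzoyl)oxy]-6-pentylbenzoic acid F6. The amine-catalysed chlorination of step 8 (SO2Cl2, catalytic 2,2,6,6-tetramethylpiperidine, PhMe–EtOAc) would then be run on this acid as the last operation, ring A again being the more electron-rich ring, to give 15 directly.

Further compounds
F1 | step 6 | 7-hydroxy-2,2-dimethyl-5-propyl-4H-1,3-benzodioxin-4-one | CCCc1cc(O)cc2OC(C)(C)OC(=O)c12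
F2 | step 6 | 7-methoxy-2,2-dimethyl-5-propyl-4H-1,3-benzodioxin-4-one | CCCc1cc(OC)cc2OC(C)(C)OC(=O)c12
F3 | step 6 | 2-hydroxy-4-methoxy-6-propylbenzoic acid | CCCc1cc(OC)cc(O)c1C(=O)O
F4 | step 8 | benzyl 4-[(5-bromo-2-hydroxy-4-methoxy-6-propylbenzoyl)oxy]-2-hydroxy-6-pentylbenzoate | CCCc1c(Br)c(OC)cc(O)c1C(=O)Oc1cc(CCCCC)c(C(=O)OCc2ccccc2)c(O)c1
F5 | step 8 | benzyl 4-[(5-bromo-3-chloro-2-hydroxy-4-methoxy-6-propylbenzoyl)oxy]-2-hydroxy-6-pentylbenzoate | CCCc1c(Br)c(OC)c(Cl)c(O)c1C(=O)Oc1cc(CCCCC)c(C(=O)OCc2ccccc2)c(O)c1
F6 | step 9 | 2-hydroxy-4-[(2-hydroxy-4-methoxy-6-propylbenzoyl)oxy]-6-pentylbenzoic acid | CCCCCc1cc(OC(=O)c2c(CCC)cc(OC)cc2O)cc(O)c1C(=O)O
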